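Locants follow the isochromene numbering for the bicycle and primes for the benzoate. The retrosynthesis cuts O2–C3 (alkynol closure), C4–C4a (Sonogashira), C1–C8a (formaldehyde, Baylis–Hillman), then the four aryl bonds C1'–C6', C1'–C2', C3'–C4' and C4'–C5'.
Enabling feature: in the benzoate ring the ester carbon C1' lies between OMe (C2') and CH3 (C6') and para to OH (C4'). This is the imprint of an ester-bearing isopropenylketene joined to methoxyethyne, so the crowded C7–O–C(=O) link is made first, from a slim acylketene, and the arene is grown on it.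
Forward order: carbocycle (ring B) from 2-methylcyclohexenone, then the benzene ring (ring C) on the tertiary ester in step 9, then enone, hydroxymethyl group, triflate and enyne, and the pyran (ring A) last by 6-endo closure.
Stereochemistry: C6 comes from a CBS reduction, C7 from osmylation anti to the allylic silyl ether, and the E-propenyl group is bought with pentenyne.
The future C8 carbonyl travels as a TES-protected carbinol until the arene is in place, because a β-keto ester beside that ketone would close to a butenolide (intramolecular Knoevenagel).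
Key step: step 9

Remark: (E)-pent-3-en-1-yne is taken to be purchasable as the pure E isomer, and methoxyethyne, too volatile to stock, is made fresh in step 8. TBS = tert-butyldimethylsilyl, TES = triethylsilyl, TIPS = triisopropylsilyl, pin = pinacolato, Tf = trifluoromethanesulfonyl.

Step 1
Reactants: 1 2-methylcyclohex-2-en-1-one
Product: 2 (R)-2-methylcyclohex-2-en-1-ol
Conditions: (S)-1-methyl-3,3-diphenyltetrahydro-1H,3H-pyrrolo[1,2-c][1,3,2]oxazaborole (10 mol %), BH3·SMe2, THF, −20 °C; MeOH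
Reagents that add atoms: none
Why: Corey–Bakshi–Shibata reduction, in which the α-methylated alkene arm of the enone plays the large group, so that the S catalyst should deliver hydride to the face that gives the R carbinol, the future C6.

Step 2
Reactants: 2 (R)-2-methylcyclohex-2-en-1-ol
Product: 3 (R)-tert-butyldimethyl[(2-methylcyclohex-2-en-1-yl)oxy]silane
Conditions: tBuMe2SiCl, imidazole, DMF, rt
Reagents that add atoms: tert-butyldimethylsilyl chloride, CC(C)(C)[Si](C)(C)Cl
Why: Routine imidazole-promoted silylation of a secondary allylic alcohol, which leaves the stereocentre untouched and installs the bulky group that steers step 3.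

Step 3
Reactants: 3 (R)-tert-butyldimethyl[(2-methylcyclohex-2-en-1-yl)oxy]silane
Product: 4 (1R,2R,3R)-3-(TBSO)-2-methylcyclohexane-1,2-diol
Conditions: OsO4 (2 mol %), N-methylmorpholine N-oxide, acetone/H2O, rt
Reagents that add atoms: N-methylmorpholine N-oxide, C[N+]1([O-])CCOCC1; water, O; both oxygens relayed by OsO4, O=[Os](=O)(=O)=O
Why: Catalytic syn-dihydroxylation, in which allylic strain with the vinylic methyl group holds the silyloxy group pseudoaxial so that osmium adds to the opposite face, placing the new tertiary C–O bond (future C7) trans to the C6 oxygen, while the configuration of the new secondary carbinol is of no consequence because it becomes the C8 carbonyl.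

Step 4
Reactants: 4 (1R,2R,3R)-3-(TBSO)-2-methylcyclohexane-1,2-diol
Product: 5 (1R,2R,6R)-2-(TBSO)-1-methyl-6-(TESO)cyclohexan-1-ol
Conditions: Et3SiCl (1.05 equiv), imidazole, CH2Cl2, 0 °C
Reagents that add atoms: triethylsilyl chloride, CC[Si](Cl)(CC)CC
Why: Chemoselective silylation, since a secondary hydroxyl reacts far faster than the neighbouring tertiary one, and the TES ether keeps the future C8 carbonyl masked so that the active-methylene ester of steps 6 and 7 has no adjacent ketone to condense with.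

Step 5
Reactants: 6 Meldrum's acid (2,2-dimethyl-1,3-dioxane-4,6-dione); 7 methacryloyl chloride
Product: 8 5-(1-hydroxy-2-methylprop-2-en-1-ylidene)-2,2-dimethyl-1,3-dioxane-4,6-dione
Conditions: pyridine, CH2Cl2, 0 °C to rt
Reagents that add atoms: none
Why: C-Acylation of Meldrum's acid with an acid chloride under pyridine, a standard entry to acylketene precursors, in which the α-methyl group of 7 tempers competing conjugate addition.

Step 6
Reactants: 5 (1R,2R,6R)-2-(TBSO)-1-methyl-6-(TESO)cyclohexan-1-ol; 8 5-(1-hydroxy-2-methylprop-2-en-1-ylidene)-2,2-dimethyl-1,3-dioxane-4,6-dione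
Product: 10 (1R,2R,6R)-2-(TBSO)-1-methyl-6-(TESO)cyclohexyl 4-methyl-3-oxopent-4-enoate, via acylketene 9 (not isolated)
Conditions: 8 (1.5 equiv), toluene, 110 °C
Reagents that add atoms: none
Why: Thermal fragmentation of the acyl Meldrum's acid (loss of acetone and CO2) releases acylketene 9, whose planar and sterically undemanding addition of O–H is the established way to acylate tertiary alcohols, so the crowded ester C–O bond is forged while the acyl part is still slim.

Step 7
Reactants: 10 (1R,2R,6R)-2-(TBSO)-1-methyl-6-(TESO)cyclohexyl 4-methyl-3-oxopent-4-enoate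
Product: 11 (1R,2R,6R)-2-(TBSO)-1-methyl-6-(TESO)cyclohexyl 2-diazo-4-methyl-3-oxopent-4-enoate
Conditions: 4-acetamidobenzenesulfonyl azide, Et3N, MeCN, 0 °C to rt
Reagents that add atoms: 4-acetamidobenzenesulfonyl azide, CC(=O)Nc1ccc(cc1)S(=O)(=O)N=[N+]=[N-]
Why: Regitz diazo transfer to the doubly activated methylene group, which is fast with a mild amine base and removes the nucleophilic carbon before the enone part can be attacked.

Step 8
Reactants: 12 chloroacetaldehyde dimethyl acetal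
Product: 14 methoxyethyne, via sodium methoxyethynide 13 (not isolated)
Conditions: NaNH2 (3 equiv), liq NH3, −33 °C; aq NaCl, −70 °C; distil into cold ClCH2CH2Cl
Reagents that add atoms: none
Why: Twofold base-induced elimination (methanol, then HCl) from the chloroacetal by sodium amide, the classical preparation of alkoxyethynes, with the third equivalent of base holding the product as its acetylide until the quench.

Step 9
Reactants: 11 (1R,2R,6R)-2-(TBSO)-1-methyl-6-(TESO)cyclohexyl 2-diazo-4-methyl-3-oxopent-4-enoate; 14 methoxyethyne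
Product: 19 (1R,2R,6R)-2-(TBSO)-1-methyl-6-(TESO)cyclohexyl 4-hydroxy-2-methoxy-6-methylbenzoate, via ester-substituted vinylketene 15 (not isolated), via vinylcyclobutenone 16 (not isolated), via dienylketene 17 (not isolated), via cyclohexadienone 18 (not isolated)
Conditions: 14 (6 equiv), degassed ClCH2CH2Cl (0.02 M), 365 nm LED, 5 °C, pressure vessel; then 80 °C
Reagents that add atoms: none
Why: Proposed new method: light absorbed by the diazo dicarbonyl chromophore expels N2 and the isopropenyl group shifts from the ketone carbon to the diazo carbon (Wolff rearrangement, bond C1'–C6'), giving ketene 15; its carbonyl carbon is attacked by the nucleophilic CH terminus of 14 (C3'–C4') and its α-carbon bonds to the methoxy-bearing carbon (C1'–C2'), a [2+2] closure of the four-membered ring of 16. On warming, ring strain drives reversible conrotatory 4π opening to dienylketene 17, and the isomer that holds the isopropenyl group cis to the ketene arm closes the six-membered ring by disrotatory 6π electrocyclisation (C4'–C5'), after which enolisation of 18 delivers the phenol. The closest known reaction type is the Danheiser benzannulation in its photochemical Wolff form, shown for unsaturated α-diazo ketones with alkynyl ethers but not for a diazo carbon that also carries an ester, whose ketenes have so far been intercepted only by alcohols, amines and imines. No lasting stereocentre is created, since the quaternary carbon of 16 becomes planar again on ring opening, and the three stereocentres of the cyclohexane are remote spectators without a chromophore at 365 nm. The step needs alkenyl rather than alkoxy migration (carbon groups on the ketone side migrate far more readily than an ester oxygen), head-to-tail [2+2] rather than [4+2] capture (secured by the strong polarisation of the ynol ether and the poor heterodiene character of an ester carbonyl) and ketene rather than carbene chemistry (favoured by an inert solvent, excess 14 and the Z ester conformation that holds the silylated ring away from the carbene carbon).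

Step 10
Reactants: 19 (1R,2R,6R)-2-(TBSO)-1-methyl-6-(TESO)cyclohexyl 4-hydroxy-2-methoxy-6-methylbenzoate
Product: 20 (1R,2R,6R)-2-(TBSO)-1-methyl-6-(TESO)cyclohexyl 2-methoxy-6-methyl-4-(TIPSO)benzoate
Conditions: iPr3SiCl, imidazole, DMF, rt
Reagents that add atoms: triisopropylsilyl chloride, CC(C)[Si](Cl)(C(C)C)C(C)C
Why: Standard silylation of the acidic para-acyl phenol, chosen as the TIPS ether because it has to survive aqueous amine, buffered peroxide and amine bases before the final fluoride step.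

Step 11
Reactants: 20 (1R,2R,6R)-2-(TBSO)-1-methyl-6-(TESO)cyclohexyl 2-methoxy-6-methyl-4-(TIPSO)benzoate
Product: 22 (1S,2R)-2-(TBSO)-1-methyl-6-oxocyclohexyl 2-methoxy-6-methyl-4-(TIPSO)benzoate, via secondary alcohol 21 (not isolated)
Conditions: 2-iodoxybenzoic acid (3 equiv), DMSO, rt
Reagents that add atoms: none
Why: 2-Iodoxybenzoic acid in DMSO is known to cleave TES ethers while sparing TBS ethers and then to oxidise the liberated alcohol in the same flask, so carbinol 21 is consumed before the hindered, mesitoate-like aroyl group could migrate to it.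

Step 12
Reactants: 22 (1S,2R)-2-(TBSO)-1-methyl-6-oxocyclohexyl 2-methoxy-6-methyl-4-(TIPSO)benzoate
Product: 24 (1S,6R)-6-(TBSO)-1-methyl-2-oxocyclohex-3-en-1-yl 2-methoxy-6-methyl-4-(TIPSO)benzoate, via trimethylsilyl enol ether 23 (not isolated)
Conditions: LiN(SiMe3)2, Me3SiCl, THF, −78 °C; then Pd(OAc)2 (1.1 equiv), MeCN, rt
Reagents that add atoms: chlorotrimethylsilane, C[Si](C)(C)Cl (its silyl group is present in 23 only)
Why: Saegusa–Ito oxidation, in which the ketone can enolise only towards the C8a methylene because C7 is quaternary, and divalent palladium turns the silyl enol ether into the enone by β-hydride elimination.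

Step 13
Reactants: 24 (1S,6R)-6-(TBSO)-1-methyl-2-oxocyclohex-3-en-1-yl 2-methoxy-6-methyl-4-(TIPSO)benzoate
Product: 25 (1S,6R)-6-(TBSO)-3-(hydroxymethyl)-1-methyl-2-oxocyclohex-3-en-1-yl 2-methoxy-6-methyl-4-(TIPSO)benzoate
Conditions: 37% aq HCHO, 4-(dimethylamino)pyridine (0.3 equiv), THF, rt
Reagents that add atoms: formaldehyde, C=O
Why: Morita–Baylis–Hillman hydroxymethylation, reliable for cyclohexenones with aqueous formaldehyde and a nucleophilic pyridine, which adds C1 at the α-carbon C8a and avoids the bis-adducts that formaldehyde gives with free 1,3-diones.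

Step 14
Reactants: 25 (1S,6R)-6-(TBSO)-3-(hydroxymethyl)-1-methyl-2-oxocyclohex-3-en-1-yl 2-methoxy-6-methyl-4-(TIPSO)benzoate
Product: 26 (1S,6R)-6-(TBSO)-3-(TBSOCH2)-1-methyl-2-oxocyclohex-3-en-1-yl 2-methoxy-6-methyl-4-(TIPSO)benzoate
Conditions: tBuMe2SiCl, imidazole, CH2Cl2, rt
Reagents that add atoms: tert-butyldimethylsilyl chloride, CC(C)(C)[Si](C)(C)Cl
Why: Routine silylation of the primary allylic alcohol so that it is neither oxidised in step 16 nor sulfonylated in step 17.

Step 15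
Reactants: 26 (1S,6R)-6-(TBSO)-3-(TBSOCH2)-1-methyl-2-oxocyclohex-3-en-1-yl 2-methoxy-6-methyl-4-(TIPSO)benzoate
Product: 28 (1S,6R)-6-(TBSO)-3-(TBSOCH2)-4-hydroxy-1-methyl-2-oxocyclohexyl 2-methoxy-6-methyl-4-(TIPSO)benzoate (C3 and C4 of the ring unassigned), via β-boryl ketone 27 (not isolated)
Conditions: B2pin2, CuCl (5 mol %), 4,5-bis(diphenylphosphino)-9,9-dimethylxanthene (5 mol %), NaOtBu (10 mol %), MeOH (2 equiv), THF, rt; then 30% H2O2, pH 7 phosphate buffer, 0 °C
Reagents that add atoms: bis(pinacolato)diboron, CC1(C)OB(OC1(C)C)B1OC(C)(C)C(C)(C)O1 (its boryl group is present in 27 only); hydrogen peroxide, OO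
Why: Copper-catalysed conjugate borylation of the enone followed by C–B oxidation, a mild β-hydroxylation in which methanol should protonate the copper enolate faster than it can expel the silyloxide, and whose two new stereocentres (C4a, C8a) need no control because step 16 erases them.

Step 16
Reactants: 28 (1S,6R)-6-(TBSO)-3-(TBSOCH2)-4-hydroxy-1-methyl-2-oxocyclohexyl 2-methoxy-6-methyl-4-(TIPSO)benzoate
Product: 29 (1S,6R)-6-(TBSO)-3-(TBSOCH2)-4-hydroxy-1-methyl-2-oxocyclohex-3-en-1-yl 2-methoxy-6-methyl-4-(TIPSO)benzoate (enol form of the 1,3-dione)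
Conditions: Dess–Martin periodinane, CH2Cl2, 0 °C to rt
Reagents that add atoms: none
Why: Dess–Martin oxidation of the β-hydroxy ketone under non-basic conditions gives the 1,3-dione, which should rest as its hydrogen-bonded enol.

Step 17
Reactants: 29 (1S,6R)-6-(TBSO)-3-(TBSOCH2)-4-hydroxy-1-methyl-2-oxocyclohex-3-en-1-yl 2-methoxy-6-methyl-4-(TIPSO)benzoate
Product: 30 (1S,6R)-6-(TBSO)-3-(TBSOCH2)-1-methyl-2-oxo-4-(TfO)cyclohex-3-en-1-yl 2-methoxy-6-methyl-4-(TIPSO)benzoate
Conditions: Tf2O, 2,6-lutidine, CH2Cl2, −78 °C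
Reagents that add atoms: trifluoromethanesulfonic anhydride, O=S(=O)(OS(=O)(=O)C(F)(F)F)C(F)(F)F
Why: O-Triflation of a cyclic 1,3-dione to a vinylogous acyl triflate, which should take place at the enol oxygen on C4a because the other oxygen is flanked by the quaternary, aroyloxy-bearing C7.

Step 18
Reactants: 30 (1S,6R)-6-(TBSO)-3-(TBSOCH2)-1-methyl-2-oxo-4-(TfO)cyclohex-3-en-1-yl 2-methoxy-6-methyl-4-(TIPSO)benzoate; 31 (E)-pent-3-en-1-yne
Product: 32 (1S,6R)-6-(TBSO)-3-(TBSOCH2)-1-methyl-2-oxo-4-[(E)-pent-3-en-1-yn-1-yl]cyclohex-3-en-1-yl 2-methoxy-6-methyl-4-(TIPSO)benzoate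
Conditions: PdCl2(PPh3)2 (5 mol %), CuI (10 mol %), iPr2NH, THF, rt
Reagents that add atoms: none
Why: Sonogashira coupling, for which β-triflyloxy enones are among the most reactive partners, forms C4–C4a at room temperature with retention of the E-alkene of 31.

Step 19
Reactants: 32 (1S,6R)-6-(TBSO)-3-(TBSOCH2)-1-methyl-2-oxo-4-[(E)-pent-3-en-1-yn-1-yl]cyclohex-3-en-1-yl 2-methoxy-6-methyl-4-(TIPSO)benzoate
Product: 33 (1S,6R)-6-hydroxy-3-(hydroxymethyl)-1-methyl-2-oxo-4-[(E)-pent-3-en-1-yn-1-yl]cyclohex-3-en-1-yl 4-hydroxy-2-methoxy-6-methylbenzoate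
Conditions: HF·pyridine, pyridine, THF, 0 °C to rt
Reagents that add atoms: none
Why: Fluoride-driven cleavage of all three silyl ethers under mildly acidic buffering, which avoids the retro-aldol, elimination and acyl-shift pathways that basic fluoride could open in the β-hydroxy ketone.

Step 20
Reactants: 33 (1S,6R)-6-hydroxy-3-(hydroxymethyl)-1-methyl-2-oxo-4-[(E)-pent-3-en-1-yn-1-yl]cyclohex-3-en-1-yl 4-hydroxy-2-methoxy-6-methylbenzoate
Product: 34 (6R,7S)-6-hydroxy-7-methyl-8-oxo-3-[(E)-prop-1-en-1-yl]-5,6,7,8-tetrahydro-1H-isochromen-7-yl 4-hydroxy-2-methoxy-6-methylbenzoate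
Conditions: AgOSO2CF3 (5 mol %), CH2Cl2, rt
Reagents that add atoms: none
Why: π-Acid-catalysed 6-endo-dig cycloisomerisation of the alkynol, in which the alkyne is polarised in one sense by the enone acceptor on the C4 side and the propenyl donor on C3, so that the hydroxyl should attack C3 (formally a 1,6-oxa-Michael addition) rather than close 5-exo to a furan-type isomer, and protodemetalation gives the 1H-isochromene.

Compound list
1 | 2-methylcyclohex-2-en-1-one | CC1=CCCCC1=O | starting material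
2 | (R)-2-methylcyclohex-2-en-1-ol | C1=C(C)[C@H](O)CCC1 | intermediate
3 | (R)-tert-butyldimethyl[(2-methylcyclohex-2-en-1-yl)oxy]silane | C1=C(C)[C@H](O[Si](C)(C)C(C)(C)C)CCC1 | intermediate
4 | (1R,2R,3R)-3-(TBSO)-2-methylcyclohexane-1,2-diol (both hydroxyls trans to OTBS) | O[C@H]1[C@@](C)(O)[C@H](O[Si](C)(C)C(C)(C)C)CCC1 | intermediate
5 | (1R,2R,6R)-2-(TBSO)-1-methyl-6-(TESO)cyclohexan-1-ol | CC[Si](CC)(CC)O[C@H]1[C@@](C)(O)[C@H](O[Si](C)(C)C(C)(C)C)CCC1 | intermediate
6 | Meldrum's acid (2,2-dimethyl-1,3-dioxane-4,6-dione) | CC1(C)OC(=O)CC(=O)O1 | starting material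
7 | methacryloyl chloride | CC(=C)C(=O)Cl | starting material
8 | 5-(1-hydroxy-2-methylprop-2-en-1-ylidene)-2,2-dimethyl-1,3-dioxane-4,6-dione | CC(=C)C(O)=C1C(=O)OC(C)(C)OC1=O | intermediate
9 | 4-methyl-3-oxopenta-1,4-dien-1-one (acylketene) | CC(=C)C(=O)C=C=O | intermediate
10 | (1R,2R,6R)-2-(TBSO)-1-methyl-6-(TESO)cyclohexyl 4-methyl-3-oxopent-4-enoate | CC[Si](CC)(CC)O[C@H]1[C@@](C)(OC(=O)CC(=O)C(C)=C)[C@H](O[Si](C)(C)C(C)(C)C)CCC1 | intermediate
11 | (1R,2R,6R)-2-(TBSO)-1-methyl-6-(TESO)cyclohexyl 2-diazo-4-methyl-3-oxopent-4-enoate | CC[Si](CC)(CC)O[C@H]1[C@@](C)(OC(=O)C(=[N+]=[N-])C(=O)C(C)=C)[C@H](O[Si](C)(C)C(C)(C)C)CCC1 | intermediate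
12 | chloroacetaldehyde dimethyl acetal | COC(CCl)OC | starting material
13 | sodium methoxyethynide | [Na+].[C-]#COC | intermediate
14 | methoxyethyne | COC#C | intermediate
15 | (1R,2R,6R)-2-(TBSO)-1-methyl-6-(TESO)cyclohexyl 3-methyl-2-(oxomethylidene)but-3-enoate (vinylketene) | CC[Si](CC)(CC)O[C@H]1[C@@](C)(OC(=O)C(=C=O)C(C)=C)[C@H](O[Si](C)(C)C(C)(C)C)CCC1 | intermediate
16 | (1R,2R,6R)-2-(TBSO)-1-methyl-6-(TESO)cyclohexyl 2-methoxy-4-oxo-1-(prop-1-en-2-yl)cyclobut-2-ene-1-carboxylate (ring carbon 1 unassigned) | CC[Si](CC)(CC)O[C@H]1[C@@](C)(OC(=O)C2(C(C)=C)C(=O)C=C2OC)[C@H](O[Si](C)(C)C(C)(C)C)CCC1 | intermediate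
17 | (1R,2R,6R)-2-(TBSO)-1-methyl-6-(TESO)cyclohexyl (2Z)-3-methoxy-5-oxo-2-(prop-1-en-2-yl)penta-2,4-dienoate (dienylketene) | CC[Si](CC)(CC)O[C@H]1[C@@](C)(OC(=O)/C(C(C)=C)=C(\OC)C=C=O)[C@H](O[Si](C)(C)C(C)(C)C)CCC1 | intermediate
18 | (1R,2R,6R)-2-(TBSO)-1-methyl-6-(TESO)cyclohexyl 6-methoxy-2-methyl-4-oxocyclohexa-1,5-diene-1-carboxylate | CC[Si](CC)(CC)O[C@H]1[C@@](C)(OC(=O)C2=C(C)CC(=O)C=C2OC)[C@H](O[Si](C)(C)C(C)(C)C)CCC1 | intermediate
19 | (1R,2R,6R)-2-(TBSO)-1-methyl-6-(TESO)cyclohexyl 4-hydroxy-2-methoxy-6-methylbenzoate | CC[Si](CC)(CC)O[C@H]1[C@@](C)(OC(=O)c2c(C)cc(O)cc2OC)[C@H](O[Si](C)(C)C(C)(C)C)CCC1 | intermediate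
20 | (1R,2R,6R)-2-(TBSO)-1-methyl-6-(TESO)cyclohexyl 2-methoxy-6-methyl-4-(TIPSO)benzoate | CC[Si](CC)(CC)O[C@H]1[C@@](C)(OC(=O)c2c(C)cc(O[Si](C(C)C)(C(C)C)C(C)C)cc2OC)[C@H](O[Si](C)(C)C(C)(C)C)CCC1 | intermediate
21 | (1R,2R,6R)-2-(TBSO)-6-hydroxy-1-methylcyclohexyl 2-methoxy-6-methyl-4-(TIPSO)benzoate | O[C@H]1[C@@](C)(OC(=O)c2c(C)cc(O[Si](C(C)C)(C(C)C)C(C)C)cc2OC)[C@H](O[Si](C)(C)C(C)(C)C)CCC1 | intermediate
22 | (1S,2R)-2-(TBSO)-1-methyl-6-oxocyclohexyl 2-methoxy-6-methyl-4-(TIPSO)benzoate | O=C1[C@@](C)(OC(=O)c2c(C)cc(O[Si](C(C)C)(C(C)C)C(C)C)cc2OC)[C@H](O[Si](C)(C)C(C)(C)C)CCC1 | intermediate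
23 | (1S,6R)-6-(TBSO)-1-methyl-2-(trimethylsilyloxy)cyclohex-2-en-1-yl 2-methoxy-6-methyl-4-(TIPSO)benzoate | C[Si](C)(C)OC1=CCC[C@@H](O[Si](C)(C)C(C)(C)C)[C@]1(C)OC(=O)c2c(C)cc(O[Si](C(C)C)(C(C)C)C(C)C)cc2OC | intermediate
24 | (1S,6R)-6-(TBSO)-1-methyl-2-oxocyclohex-3-en-1-yl 2-methoxy-6-methyl-4-(TIPSO)benzoate | O=C1[C@@](C)(OC(=O)c2c(C)cc(O[Si](C(C)C)(C(C)C)C(C)C)cc2OC)[C@H](O[Si](C)(C)C(C)(C)C)CC=C1 | intermediate
25 | (1S,6R)-6-(TBSO)-3-(hydroxymethyl)-1-methyl-2-oxocyclohex-3-en-1-yl 2-methoxy-6-methyl-4-(TIPSO)benzoate | O=C1[C@@](C)(OC(=O)c2c(C)cc(O[Si](C(C)C)(C(C)C)C(C)C)cc2OC)[C@H](O[Si](C)(C)C(C)(C)C)CC=C1CO | intermediate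
26 | (1S,6R)-6-(TBSO)-3-(TBSOCH2)-1-methyl-2-oxocyclohex-3-en-1-yl 2-methoxy-6-methyl-4-(TIPSO)benzoate | O=C1[C@@](C)(OC(=O)c2c(C)cc(O[Si](C(C)C)(C(C)C)C(C)C)cc2OC)[C@H](O[Si](C)(C)C(C)(C)C)CC=C1CO[Si](C)(C)C(C)(C)C | intermediate
27 | (1S,6R)-6-(TBSO)-3-(TBSOCH2)-1-methyl-2-oxo-4-(Bpin)cyclohexyl 2-methoxy-6-methyl-4-(TIPSO)benzoate (ring C3 and C4 unassigned) | O=C1[C@@](C)(OC(=O)c2c(C)cc(O[Si](C(C)C)(C(C)C)C(C)C)cc2OC)[C@H](O[Si](C)(C)C(C)(C)C)CC(B3OC(C)(C)C(C)(C)O3)C1CO[Si](C)(C)C(C)(C)C | intermediate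
28 | (1S,6R)-6-(TBSO)-3-(TBSOCH2)-4-hydroxy-1-methyl-2-oxocyclohexyl 2-methoxy-6-methyl-4-(TIPSO)benzoate (ring C3 and C4 unassigned) | O=C1[C@@](C)(OC(=O)c2c(C)cc(O[Si](C(C)C)(C(C)C)C(C)C)cc2OC)[C@H](O[Si](C)(C)C(C)(C)C)CC(O)C1CO[Si](C)(C)C(C)(C)C | intermediate
29 | (1S,6R)-6-(TBSO)-3-(TBSOCH2)-4-hydroxy-1-methyl-2-oxocyclohex-3-en-1-yl 2-methoxy-6-methyl-4-(TIPSO)benzoate (enol of the 1,3-dione) | O=C1[C@@](C)(OC(=O)c2c(C)cc(O[Si](C(C)C)(C(C)C)C(C)C)cc2OC)[C@H](O[Si](C)(C)C(C)(C)C)CC(O)=C1CO[Si](C)(C)C(C)(C)C | intermediate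
30 | (1S,6R)-6-(TBSO)-3-(TBSOCH2)-1-methyl-2-oxo-4-(TfO)cyclohex-3-en-1-yl 2-methoxy-6-methyl-4-(TIPSO)benzoate | O=C1[C@@](C)(OC(=O)c2c(C)cc(O[Si](C(C)C)(C(C)C)C(C)C)cc2OC)[C@H](O[Si](C)(C)C(C)(C)C)CC(OS(=O)(=O)C(F)(F)F)=C1CO[Si](C)(C)C(C)(C)C | intermediate
31 | (E)-pent-3-en-1-yne | C/C=C/C#C | starting material
32 | (1S,6R)-6-(TBSO)-3-(TBSOCH2)-1-methyl-2-oxo-4-[(E)-pent-3-en-1-yn-1-yl]cyclohex-3-en-1-yl 2-methoxy-6-methyl-4-(TIPSO)benzoate | O=C1[C@@](C)(OC(=O)c2c(C)cc(O[Si](C(C)C)(C(C)C)C(C)C)cc2OC)[C@H](O[Si](C)(C)C(C)(C)C)CC(C#C/C=C/C)=C1CO[Si](C)(C)C(C)(C)C | intermediate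
33 | (1S,6R)-6-hydroxy-3-(hydroxymethyl)-1-methyl-2-oxo-4-[(E)-pent-3-en-1-yn-1-yl]cyclohex-3-en-1-yl 4-hydroxy-2-methoxy-6-methylbenzoate | O=C1[C@@](C)(OC(=O)c2c(C)cc(O)cc2OC)[C@H](O)CC(C#C/C=C/C)=C1CO | intermediate
34 | (6R,7S)-6-hydroxy-7-methyl-8-oxo-3-[(E)-prop-1-en-1-yl]-5,6,7,8-tetrahydro-1H-isochromen-7-yl 4-hydroxy-2-methoxy-6-methylbenzoate | C/C=C/C1=CC2=C(CO1)C(=O)[C@@](C)(OC(=O)c1c(C)cc(O)cc1OC)[C@H](O)C2 | target

Total step count: 20.
Longest linear sequence: 18 (steps 1–4, 6, 7 and 9–20). Steps 5 and 8 are side branches.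

Steps most likely to fail

Step 9. Carbene-type reactions may outrun the Wolff and [2+2] sequence: C–H insertion, addition to the alkyne with furan formation, or [4+2] capture of the ester-bearing ketene. The cyclobutenone may also fail to open cleanly.
- The fallback uses the known ketene trapping and aldol aromatisation of diketo-dioxinones. It sets out from 5 and comes back to the route at 20.
- The lithium dienolate of commercial 2,2,6-trimethyl-4H-1,3-dioxin-4-one is acetylated with acetyl chloride to 2,2-dimethyl-6-(2-oxopropyl)-4H-1,3-dioxin-4-one F1.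
- The dianion of F1 is acetylated again with N-acetylimidazole to 2,2-dimethyl-6-(2,4-dioxopentyl)-4H-1,3-dioxin-4-one F2.
- Heating F2 with 5 in toluene releases acetone and a triketo-ketene, which the tertiary hydroxyl traps as the 3,5,7-trioxooctanoate ester F3.
- Cs2CO3 and then mild acid close C2 onto C7 and dehydrate to the 2,4-dihydroxy-6-methylbenzoate ester F4.
- The non-chelated para hydroxyl is silylated selectively (iPr3SiCl, imidazole) to the 2-hydroxy-6-methyl-4-(TIPSO)benzoate ester F5.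
- Mitsunobu methylation of the remaining ortho hydroxyl (MeOH, PPh3, diisopropyl azodicarboxylate) gives 20.

Step 16. The enolisable 2-(silyloxymethyl)-1,3-dione may shed silanol by an E1cB process, or be over-oxidised at C8a, before it can be triflated.
- The fallback avoids the dione altogether. It sets out from 26 and comes back to the route at 32, replacing steps 15–18.
- Compound 31 is metalated (n-BuLi, then ZnBr2) to (E)-pent-3-en-1-yn-1-ylzinc bromide F6.
- F6 is added to 26 in the presence of tBuMe2SiOSO2CF3 (silyl-triflate-promoted conjugate alkynylation). The product is the 2,6-bis(TBSO)-3-(TBSOCH2)-4-pentenynylcyclohex-2-enyl ester F7.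
- Saegusa–Ito oxidation of this silyl enol ether with Pd(OAc)2 restores the C4a=C8a double bond and gives 32.

Step 6. The crowded tertiary hydroxyl may capture the acylketene too slowly. Ketene dimerisation, self-Michael addition of the enone keto ester or acid-induced loss of the TES group could then take over.
- The fallback builds the diazo keto ester from a diazoacetate. It sets out from 5 and comes back to the route at 11, replacing steps 5–7.
- The small and very reactive bromoacetyl bromide (pyridine, CH2Cl2) gives the bromoacetate F8.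
- N,N'-Ditosylhydrazine and DBU convert F8 into the diazoacetate F9.
- DBU-catalysed aldol-type addition of F9 to methacrolein gives the 2-diazo-3-hydroxy-4-methylpent-4-enoate F10.
- Dess–Martin oxidation of this allylic alcohol gives 11.

Further compounds
F1 | step 9 | 2,2-dimethyl-6-(2-oxopropyl)-4H-1,3-dioxin-4-one | CC(=O)CC1=CC(=O)OC(C)(C)O1
F2 | step 9 | 2,2-dimethyl-6-(2,4-dioxopentyl)-4H-1,3-dioxin-4-one | CC(=O)CC(=O)CC1=CC(=O)OC(C)(C)O1
F3 | step 9 | (1R,2R,6R)-2-(TBSO)-1-methyl-6-(TESO)cyclohexyl 3,5,7-trioxooctanoate | CC[Si](CC)(CC)O[C@H]1[C@@](C)(OC(=O)CC(=O)CC(=O)CC(C)=O)[C@H](O[Si](C)(C)C(C)(C)C)CCC1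
F4 | step 9 | (1R,2R,6R)-2-(TBSO)-1-methyl-6-(TESO)cyclohexyl 2,4-dihydroxy-6-methylbenzoate | CC[Si](CC)(CC)O[C@H]1[C@@](C)(OC(=O)c2c(C)cc(O)cc2O)[C@H](O[Si](C)(C)C(C)(C)C)CCC1
F5 | step 9 | (1R,2R,6R)-2-(TBSO)-1-methyl-6-(TESO)cyclohexyl 2-hydroxy-6-methyl-4-(TIPSO)benzoate | CC[Si](CC)(CC)O[C@H]1[C@@](C)(OC(=O)c2c(C)cc(O[Si](C(C)C)(C(C)C)C(C)C)cc2O)[C@H](O[Si](C)(C)C(C)(C)C)CCC1
F6 | step 16 | (E)-pent-3-en-1-yn-1-ylzinc bromide | C/C=C/C#C[Zn]Br
F7 | step 16 | (1S,6R)-2,6-bis(TBSO)-3-(TBSOCH2)-1-methyl-4-[(E)-pent-3-en-1-yn-1-yl]cyclohex-2-en-1-yl 2-methoxy-6-methyl-4-(TIPSO)benzoate (ring C4 unassigned) | CC(C)(C)[Si](C)(C)OC1=C(CO[Si](C)(C)C(C)(C)C)C(C#C/C=C/C)C[C@@H](O[Si](C)(C)C(C)(C)C)[C@]1(C)OC(=O)c2c(C)cc(O[Si](C(C)C)(C(C)C)C(C)C)cc2OC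
F8 | step 6 | (1R,2R,6R)-2-(TBSO)-1-methyl-6-(TESO)cyclohexyl bromoacetate | CC[Si](CC)(CC)O[C@H]1[C@@](C)(OC(=O)CBr)[C@H](O[Si](C)(C)C(C)(C)C)CCC1
F9 | step 6 | (1R,2R,6R)-2-(TBSO)-1-methyl-6-(TESO)cyclohexyl diazoacetate | CC[Si](CC)(CC)O[C@H]1[C@@](C)(OC(=O)C=[N+]=[N-])[C@H](O[Si](C)(C)C(C)(C)C)CCC1
F10 | step 6 | (1R,2R,6R)-2-(TBSO)-1-methyl-6-(TESO)cyclohexyl 2-diazo-3-hydroxy-4-methylpent-4-enoate (carbinol carbon unassigned) | CC[Si](CC)(CC)O[C@H]1[C@@](C)(OC(=O)C(=[N+]=[N-])C(O)C(C)=C)[C@H](O[Si](C)(C)C(C)(C)C)CCC1
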